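# Haterumaimide B: total synthesis proposal built on an intramolecular vinylallene Diels–Alder reaction

## Structural features

Haterumaimide B (labdane numbering throughout) is a trans-decalin (ring A: C1–C5 and C10; ring B: C5–C10). C9 carries, through the C11 methylene, the carbinol C12, which bears a succinimide (ring C: C13, C14, C15, N, C16). Ring A holds a vicinal trans-diequatorial dichloride (2α,3β; 2R,3R), and C3 is neopentyl because it sits next to the gem-dimethyl carbon C4. C5 (H α), the quaternary C10 (CH3 β) and C9 (side chain β, equatorial) are contiguous along the ring fusion. The syn pair C12 (S)/C13 (R) is insulated from them by C11 and needs its own control. Ring B contains the C6 ketone and the C8=C17 exocyclic methylene, a β,γ-unsaturated ketone that lies uphill from its conjugated C7=C8 isomer.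

The fragile groups are this enone (acid and base), C5 (epimerisable, and as an enolate γ to C3–Cl), the β-hydroxy imide (retro-aldol, dehydration) and the secondary chlorides (elimination).

The real difficulty has three parts:
- The diequatorial dichloride cannot come from addition to a ring A alkene (this gives the diaxial isomer) or from substitution at C3.
- The C6 oxygen sits on a carbon that neither a cationic polyene cyclisation nor the drimane chiral pool functionalises.
- The alkene position is contra-thermodynamic.

The key step exploits the array C5–C6(=O)–C7–C8(=C17) of ring B. This array is the C7-protonated form of the dienol ether C6(OR)=C7–C8=C17. That dienol ether is the retron of a Diels–Alder adduct between the 2-oxygenated vinylallene C5=C6(OR)–C7=C8=C17 and the C9=C10 alkene. With C1–C4 as the tether, the same event closes ring A around a dichloride that was set on an open chain.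

## Logic of the disconnections

**32 ⇒ 31.** The bond cut is C7–H, with silicon returned to the C6 oxygen. The ketone stays in the masked form that the key step itself delivers, so no protecting group is added and C8=C17 cannot migrate during the end game. The forward protonation must be kinetic at C7.

**31 ⇒ 29 (through 30).** The bonds cut are N–C16 and N–C15. Nitrogen enters last as ammonia between two acyl groups of different reactivity. Ring C is reduced to an open succinate. The forward step must be mild enough for the β-hydroxy carbonyl unit.

**29 ⇒ 23 + 26.** The bond cut is C12–C13. Both side-chain stereocentres arise together, and a C4 unit is removed. Because C9 is too remote to steer this pair, the forward step must be reagent-controlled.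

**26 ⇒ 24 + 25.** The bond cut is the N–acyl bond, which leads to two commercial compounds.

**23 ⇒ 20 + 21 (through 22).** The bond cut is C11–C12, formed as C11=C12. The dienophile of the key step needs a carbonyl carbon at C11, so C12 can only be added afterwards. The forward chemistry must be non-basic because C9–H of 20 is both allylic and α to a carbonyl group.

**20 ⇒ 19.** C11–H is exchanged for C11–OCH3. This is an oxidation-level change only. The ester is the form in which C11 survives the steps before the key step.

**19 ⇒ 18 (key disconnection).** The bonds cut are C5–C10 and C8–C9. Both carbocycles, the stereocentres C5, C9 and C10, the C6 oxygen and the exocyclic methylene are traced back to one acyclic chain whose only stereocentres are C2 and C3. In one sentence: rings A and B are closed together by an intramolecular Diels–Alder reaction of acyclic 18. The forward step must form a bond between a neopentyl carbon and a fully substituted one. It must also choose the anti transition state on the face set by the two chlorines.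

**18 ⇒ 17 ⇒ 16.** The changes are C7–H (with C17–O restored) and then O–Si. The sensitive allene is generated last from a robust alkyne. The enol silane is made while C5 is the only enolisable position. The forward steps must give the Z enol silane and deliver hydride at C7.

**16 ⇒ 12 + 13 (through 15).** The bond cut is C6–C7. A three-carbon alkyne supplies C7, C8 and C17. The addition must tolerate an ester, a carbonate and two chlorides.

**12 ⇒ 10.** C6=O is traced back to C6=CH2. A terminal alkene is an inert placeholder for the aldehyde during the chlorination chemistry. The cleavage must spare the enoate alkene.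

**10 ⇒ 9.** C2–Cl is traced back to C2–O of opposite configuration. The syn dichloride is reached from the anti chlorohydrin that acyclic stereocontrol gives naturally. The forward step must be a clean inversion at the non-neopentyl carbon.

**9 ⇒ 5 + 8, and 8 ⇒ 6.** The bond cut is C1–C2. One vinylogous aldol step brings in C1, C10, its methyl group, C9 and C11 with the E alkene in place. It needs γ-selectivity, E geometry and 1,2-anti induction from C3.

**5 ⇒ 4.** The bond cut is C3–Cl. This is the only stereocentre of the decalin part that is set by a catalyst, and all the others are relayed from it. Putting chlorine on C3 by electrophilic chlorination avoids any substitution at the neopentyl carbon.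

**4 ⇒ 3 ⇒ 1 + 2.** The bonds cut are C4–C5 (a [3,3] shift that creates the quaternary C4) and then the carbinol C–C bond. This leads to two commodity chemicals.

## Other disconnections considered

**Alternative 1:** This is the first plan that comes to mind.
- *Cut:* C12–C13 is the strategic bond, formed by an auxiliary-controlled aldol reaction on keto aldehyde A1. The decalin is drawn from a cation–olefin bicyclisation (C4–C5 and C9–C10) of a chlorinated polyene, which would deliver the 6-deoxy aldehyde A2 or a close relative.
- *Ground for rejection:* A C6 carbonyl cannot be carried through the cyclisation because it would be conjugated with the C5=C10 alkene that must act as the nucleophile. C6 of A2 would therefore have to be oxidised late. It is an unactivated methylene between a tertiary carbon and the more reactive allylic C7. The initiating C4 cation would also be flanked by two C–Cl dipoles.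
- *Comparison:* The aldol bond simplifies only the side chain, so the plan leaves the real difficulty in place. The chosen plan keeps the aldol as a tactic and solves ring B in the key step.

**Alternative 2:**
- *Cut:* C7–C8 and C9–C10. The forward key step is an intermolecular Diels–Alder reaction of the ring A silyloxy diene A3 with methyl buta-2,3-dienoate A4, giving adduct A5.
- *Ground for rejection:* Only ring B is formed, and A3 needs an enantioselective trans-dichlorination of a cyclic precursor of its own. Its s-cis form is twisted by the flanking C4 gem-dimethyl and C10 methyl groups. The quaternary C10 would have to form in a bimolecular reaction. The π-face at C10 would be chosen only by two remote pseudo-equatorial chlorines. C5 would still have to be set afterwards.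
- *Comparison:* The intramolecular version forms two rings, has an entropic advantage, and translates the chlorines into a chair preference.

**Alternative 3:**
- *Cut:* C6–C7. The forward key step is a type 2 carbonyl–ene cyclisation (Me2AlCl) of the monocyclic aldehyde A6 to the 6-hydroxy decalin A7, followed by oxidation.
- *Ground for rejection:* The step gives the 1,3-relation of oxygen and exocyclic methylene correctly, but it forms one bond and no ring stereocentre of the target. A6 already contains C2, C3, C5, C9 and C10, including the congested C5/C10/C9 triad on a flexible monocycle.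
- *Comparison:* The precursor is hardly simpler than the product, and the step count grows.

Key step: step 12

Assumption 1: (2S,5S)-2,5-diphenylpyrrolidine is taken to give the (R)-chloride 5. If the sense of induction is the reverse, its antipode is used and nothing else changes.
Assumption 2: compounds 13 and 21 are taken as commercial. Drimane C12 is the same atom as labdane C17.

## Steps

Step 1
Reactants: 1 3-methylbut-2-enal; 2 allylmagnesium bromide
Product: 3 6-methylhepta-1,5-dien-4-ol (racemic)
Conditions: Et2O, −78 to 0 °C; aq NH4Cl
Reagents that add atoms: none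
Why: Grignard 1,2-addition; allyl Grignard reagents attack the carbonyl carbon of enals and not the hindered β-carbon. The carbinol centre is racemic and disappears in step 2.

Step 2
Reactants: 3 6-methylhepta-1,5-dien-4-ol
Product: 4 3,3-dimethylhex-5-enal
Conditions: KH, 18-crown-6, THF, 0 °C to rt; pH 7 buffer at −78 °C
Reagents that add atoms: none
Why: Anionic oxy-Cope rearrangement; the potassium alkoxide accelerates the [3,3] shift that forms C4–C5 and the quaternary C4, and the enolate is protonated on work-up. Together with step 1 this is a formal conjugate allylation of the enal.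

Step 3
Reactants: 4 3,3-dimethylhex-5-enal
Product: 5 (2R)-2-chloro-3,3-dimethylhex-5-enal
Conditions: NCS, (2S,5S)-2,5-diphenylpyrrolidine (10 mol %), CH2Cl2, 0 °C to rt; used without chromatography
Reagents that add atoms: N-chlorosuccinimide, O=C1CCC(=O)N1Cl
Why: Enamine-catalysed enantioselective α-chlorination of an aldehyde, a reaction type that accepts aldehydes with a quaternary β-carbon. The twofold-symmetric amine shields one enamine face and sets C3 (R), and the bulky neighbour slows racemisation of 5.

Step 4
Reactants: 6 methyl 3-methylbut-2-enoate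
Product: 8 [(1-methoxy-3-methylbuta-1,3-dien-1-yl)oxy]trimethylsilane, via lithium dienolate 7 (not isolated)
Conditions: LiN(i-Pr)2, THF, −78 °C; then Me3SiCl
Reagents that add atoms: chlorotrimethylsilane, C[Si](C)(C)Cl
Why: γ-Deprotonation of the senecioate followed by O-silylation is the standard entry to the vinylogous silyl ketene acetal. The geometry of the ketene acetal has no bearing on step 5.

Step 5
Reactants: 5 (2R)-2-chloro-3,3-dimethylhex-5-enal; 8 [(1-methoxy-3-methylbuta-1,3-dien-1-yl)oxy]trimethylsilane
Product: 9 methyl (2E,5S,6R)-6-chloro-5-hydroxy-3,7,7-trimethyldeca-2,9-dienoate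
Conditions: BF3·OEt2, CH2Cl2–Et2O, −78 °C; aq NaHCO3
Reagents that add atoms: none
Why: Vinylogous Mukaiyama aldol reaction; the dienolate attacks through its unhindered γ-carbon in an open transition state, forms C1–C2 and should give the E-enoate from its s-trans form. The Cornforth (polar Felkin–Anh) arrangement of the α-chloro aldehyde, reinforced by the bulky C4 group, directs attack to give the 1,2-anti chlorohydrin (C2 S).

Step 6
Reactants: 9 methyl (2E,5S,6R)-6-chloro-5-hydroxy-3,7,7-trimethyldeca-2,9-dienoate
Product: 10 methyl (2E,5R,6R)-5,6-dichloro-3,7,7-trimethyldeca-2,9-dienoate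
Conditions: 1-chloro-N,N,2-trimethylprop-1-en-1-amine, CH2Cl2, 0 °C to rt
Reagents that add atoms: 1-chloro-N,N,2-trimethylprop-1-en-1-amine, CC(C)=C(Cl)N(C)C
Why: Deoxychlorination by an α-chloroenamine; the alkoxy-iminium chloride collapses by SN2 attack of chloride with inversion at C2, which turns the anti chlorohydrin into the syn (2R,3R) dichloride. The medium is neutral, so vinylogous elimination towards the dienoate is not triggered, and the adjacent C3–Cl disfavours ionisation.

Step 7
Reactants: 10 methyl (2E,5R,6R)-5,6-dichloro-3,7,7-trimethyldeca-2,9-dienoate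
Product: 12 methyl (2E,5R,6R)-5,6-dichloro-3,7,7-trimethyl-9-oxonon-2-enoate, via vicinal diol 11 (not isolated)
Conditions: K2OsO4·2H2O (cat.), NaIO4, 2,6-lutidine, dioxane–H2O, rt
Reagents that add atoms: sodium periodate, [Na+].[O-]I(=O)(=O)=O
Why: Lemieux–Johnson cleavage; osmylation prefers the monosubstituted, electron-richer terminal alkene over the trisubstituted alkene deactivated by the ester. Lutidine buffers the medium, and the chlorides are inert.

Step 8
Reactants: 12 methyl (2E,5R,6R)-5,6-dichloro-3,7,7-trimethyl-9-oxonon-2-enoate; 13 methyl prop-2-yn-1-yl carbonate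
Product: 15 methyl (2E,5R,6R)-5,6-dichloro-9-hydroxy-12-[(methoxycarbonyl)oxy]-3,7,7-trimethyldodec-2-en-10-ynoate (both C9 epimers), via zinc acetylide 14 (not isolated)
Conditions: 13, Zn(OTf)2, Et3N, PhMe, rt; then 12
Reagents that add atoms: none
Why: Addition of a zinc acetylide generated in situ from a terminal alkyne, Zn(OTf)2 and an amine forms C6–C7 and tolerates esters, the carbonate and alkyl chlorides. The neopentyl α-carbon of 12 slows self-aldol reaction, and the new carbinol centre is removed in step 9.

Step 9
Reactants: 15 methyl (2E,5R,6R)-5,6-dichloro-9-hydroxy-12-[(methoxycarbonyl)oxy]-3,7,7-trimethyldodec-2-en-10-ynoate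
Product: 16 methyl (2E,5R,6R)-5,6-dichloro-12-[(methoxycarbonyl)oxy]-3,7,7-trimethyl-9-oxododec-2-en-10-ynoate
Conditions: Dess–Martin periodinane, CH2Cl2, 0 °C to rt
Reagents that add atoms: none
Why: Dess–Martin oxidation of a propargylic alcohol to the ynone under neutral conditions. Both epimers converge on one compound.

Step 10
Reactants: 16 methyl (2E,5R,6R)-5,6-dichloro-12-[(methoxycarbonyl)oxy]-3,7,7-trimethyl-9-oxododec-2-en-10-ynoate
Product: 17 methyl (2E,5R,6R,8Z)-5,6-dichloro-12-[(methoxycarbonyl)oxy]-3,7,7-trimethyl-9-[(triisopropylsilyl)oxy]dodeca-2,8-dien-10-ynoate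
Conditions: i-Pr3SiOTf, i-Pr2NEt, CH2Cl2, −78 to 0 °C
Reagents that add atoms: triisopropylsilyl trifluoromethanesulfonate, CC(C)[Si](OS(=O)(=O)C(F)(F)F)(C(C)C)C(C)C
Why: Soft enolisation of a ketone by a silyl triflate and a hindered amine; C5 is the only α-position that bears hydrogen, and no free enolate forms, so 1,3-elimination of C3–Cl to a cyclopropane is avoided. In the O-silylated ketone the silyl group lies on the side of the slim alkynyl group, so C4 should settle cis to oxygen and trans to C7 (Z).

Step 11
Reactants: 17 methyl (2E,5R,6R,8Z)-5,6-dichloro-12-[(methoxycarbonyl)oxy]-3,7,7-trimethyl-9-[(triisopropylsilyl)oxy]dodeca-2,8-dien-10-ynoate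
Product: 18 methyl (2E,5R,6R,8Z)-5,6-dichloro-3,7,7-trimethyl-9-[(triisopropylsilyl)oxy]dodeca-2,8,10,11-tetraenoate
Conditions: Pd2(dba)3·CHCl3 (2.5 mol %), PBu3 (10 mol %), HCO2NH4, THF, rt; filtration through neutral alumina
Reagents that add atoms: none
Why: Palladium-catalysed hydrogenolysis of an alk-2-ynyl carbonate with formate, a known route to 1,2-dienes. Zerovalent palladium adds in the SN2′ sense to give a σ-allenylpalladium species with the metal on C7, formate loses CO2 to give the hydride, and reductive elimination forms C7–H and the terminal allene.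

Step 12
Reactants: 18 methyl (2E,5R,6R,8Z)-5,6-dichloro-3,7,7-trimethyl-9-[(triisopropylsilyl)oxy]dodeca-2,8,10,11-tetraenoate
Product: 19 methyl 2α,3β-dichloro-6-(triisopropylsilyloxy)drima-6,8(12)-dien-11-oate (5α-H, 9α-H, 10β-CH3)
Conditions: PhMe (0.005 M), BHT (cat.), 100 °C, base-washed glass
Reagents that add atoms: none
Why: Thermal type 1 intramolecular Diels–Alder reaction of a 2-silyloxy vinylallene with a tethered E-enoate; the closest known types are the intramolecular cycloadditions of siloxy vinylallenes and of 2-silyloxy-1,7,9-decatrienes. The 4π unit C5=C6–C7=C8 and the 2π unit C9=C10 combine suprafacially, and C5–C10 and C8–C9 form in one concerted but asynchronous event led by the bond from the enol-silane carbon C5 to the enoate β-carbon C10, so polarity and tether fix the same regiochemistry. Ring B closes as the new cyclohexene of the [4+2] addition, and ring A closes as the six-membered tether ring (C5, C4, C3, C2, C1, C10) in a chair-like array helped by the gem-dimethyl group. The allene lends only C7=C8: the orthogonal C8=C17 bond stays behind as the exocyclic methylene, leaves no inside substituent at the diene terminus (easy s-cis form) and releases the strain of the sp carbon, which is why a β,β-disubstituted enoate should suffice as dienophile. C9 is controlled by the E geometry of the enoate, which places CO2CH3 and the C10 methyl group cis (both β). The trans relation of C5–H and C10–CH3 follows from the Z enol silane (C4 outside) reacting through the anti transition state with ester and methyl group endo. The absolute sense follows from C2 and C3, because only one of the two anti chairs keeps both C–Cl bonds equatorial, while the other puts C2–Cl 1,3-diaxial to the C4 and C10 methyl groups. The product holds the ketone as its dienol silane, so C8=C17 cannot move into conjugation in the following steps.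

Step 13
Reactants: 19 methyl 2α,3β-dichloro-6-(triisopropylsilyloxy)drima-6,8(12)-dien-11-oate
Product: 20 2α,3β-dichloro-6-(triisopropylsilyloxy)drima-6,8(12)-dien-11-al
Conditions: i-Bu2AlH (1.1 equiv), CH2Cl2, −78 °C; MeOH, then aq potassium sodium tartrate; used at once
Reagents that add atoms: none
Why: Partial reduction of a hindered methyl ester; the tetrahedral aluminate next to the quaternary C10 should persist at −78 °C until the quench. The enol silane and the chlorides are inert, and the neutral work-up leaves C9 untouched.

Step 14
Reactants: 20 2α,3β-dichloro-6-(triisopropylsilyloxy)drima-6,8(12)-dien-11-al; 21 2-(dichloromethyl)-4,4,5,5-tetramethyl-1,3,2-dioxaborolane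
Product: 22 pinacol (11E)-2α,3β-dichloro-6-(triisopropylsilyloxy)-13,14,15,16-tetranorlabda-6,8(17),11-trien-12-ylboronate
Conditions: CrCl2, LiI, THF, rt
Reagents that add atoms: none
Why: Takai–Utimoto olefination with the geminal dichromium reagent formed from 21; it forms C11=C12, is selective for aldehydes, gives the E alkene and is not basic. Simple secondary alkyl chlorides are not reduced by CrCl2 under these conditions.

Step 15
Reactants: 22 pinacol (11E)-2α,3β-dichloro-6-(triisopropylsilyloxy)-13,14,15,16-tetranorlabda-6,8(17),11-trien-12-ylboronate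
Product: 23 2α,3β-dichloro-6-(triisopropylsilyloxy)-13,14,15,16-tetranorlabda-6,8(17)-dien-12-al
Conditions: NaBO3·4H2O, THF–H2O, rt
Reagents that add atoms: sodium perborate, [Na+].[O-]OB=O
Why: Oxidation of an alkenylboronate; 1,2-migration of the alkenyl group from boron to oxygen gives the enol borate, which tautomerises to the aldehyde with C11 as CH2. The nucleophilic peroxide does not attack the electron-rich dienol silane.

Step 16
Reactants: 24 (R)-4-benzyloxazolidin-2-one; 25 methyl 4-chloro-4-oxobutanoate
Product: 26 methyl 4-[(4R)-4-benzyl-2-oxooxazolidin-3-yl]-4-oxobutanoate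
Conditions: Et3N, DMAP (cat.), CH2Cl2, 0 °C to rt
Reagents that add atoms: none
Why: DMAP-catalysed N-acylation of an oxazolidinone by an acid chloride. The stereocentre of the auxiliary is not involved.

Step 17
Reactants: 23 2α,3β-dichloro-6-(triisopropylsilyloxy)-13,14,15,16-tetranorlabda-6,8(17)-dien-12-al; 26 methyl 4-[(4R)-4-benzyl-2-oxooxazolidin-3-yl]-4-oxobutanoate
Product: 29 syn-aldol adduct (12S-OH; 13R; C15 methyl ester; C16 bound to the (R)-4-benzyl-2-oxazolidinone; ring B as in 23), via boron enolate 27 (not isolated), via boron aldolate 28 (not isolated)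
Conditions: 26, Bu2BOTf, Et3N, CH2Cl2, −78 to 0 °C; then 23, −78 to 0 °C; then pH 7 buffer, MeOH, H2O2, 0 °C
Reagents that add atoms: none
Why: Evans syn aldol reaction; boron enolisation takes place only at the chelated imide carbonyl and gives the Z enolate, which reacts through a Zimmerman–Traxler chair with the auxiliary dipole opposed. The (R)-benzyl auxiliary gives 12S,13R under reagent control, which is needed because C9 is too remote to steer the pair.

Step 18
Reactants: 29 syn-aldol adduct
Product: 31 6-O-triisopropylsilyl dienol ether of haterumaimide B (Δ6 and Δ8(17); 12S; 13R), via hydroxy amide ester 30 (not isolated)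
Conditions: NH3 (7 M in MeOH), THF, 0 °C to rt
Reagents that add atoms: ammonia, N
Why: Ammonolysis of the activated exocyclic acyl–N bond gives primary amide 30, which closes onto the C15 methyl ester (5-exo-trig); if the ester is attacked first, the amide closes onto the acyl oxazolidinone instead, so both orders converge on 31. The imide N–H is the most acidic site and is held as its ammonium salt, which makes 31 the sink and shields C13 from epimerisation.

Step 19
Reactants: 31 6-O-triisopropylsilyl dienol ether of haterumaimide B
Product: 32 haterumaimide B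
Conditions: Bu4NF, AcOH (1:1), THF, −40 to 0 °C; pH 7 buffer
Reagents that add atoms: none
Why: Fluoride removes silicon and frees the extended dienolate, which acetic acid protonates kinetically at the α-carbon C7; this is the known deconjugative protonation of dienolates and gives the β,γ-unsaturated ketone. The buffer and low temperature keep the product from re-enolising, and C5 is not touched.

## Compound list

1 | 3-methylbut-2-enal | CC(C)=CC=O | starting material
2 | allylmagnesium bromide | C=CC[Mg]Br | starting material
3 | 6-methylhepta-1,5-dien-4-ol (racemic) | C=CCC(O)C=C(C)C | intermediate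
4 | 3,3-dimethylhex-5-enal | C=CCC(C)(C)CC=O | intermediate
5 | (2R)-2-chloro-3,3-dimethylhex-5-enal | C=CCC(C)(C)[C@@H](Cl)C=O | intermediate
6 | methyl 3-methylbut-2-enoate | CC(C)=CC(=O)OC | starting material
7 | lithium dienolate of 6 | C=C(C)C=C(OC)O[Li] | intermediate
8 | [(1-methoxy-3-methylbuta-1,3-dien-1-yl)oxy]trimethylsilane | C=C(C)C=C(OC)O[Si](C)(C)C | intermediate
9 | methyl (2E,5S,6R)-6-chloro-5-hydroxy-3,7,7-trimethyldeca-2,9-dienoate | C=CCC(C)(C)[C@@H](Cl)[C@@H](O)C/C(C)=C/C(=O)OC | intermediate
10 | methyl (2E,5R,6R)-5,6-dichloro-3,7,7-trimethyldeca-2,9-dienoate | C=CCC(C)(C)[C@@H](Cl)[C@H](Cl)C/C(C)=C/C(=O)OC | intermediate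
11 | methyl (2E,5R,6R)-5,6-dichloro-9,10-dihydroxy-3,7,7-trimethyldec-2-enoate (C9 epimers) | OCC(O)CC(C)(C)[C@@H](Cl)[C@H](Cl)C/C(C)=C/C(=O)OC | intermediate
12 | methyl (2E,5R,6R)-5,6-dichloro-3,7,7-trimethyl-9-oxonon-2-enoate | O=CCC(C)(C)[C@@H](Cl)[C@H](Cl)C/C(C)=C/C(=O)OC | intermediate
13 | methyl prop-2-yn-1-yl carbonate | C#CCOC(=O)OC | starting material
14 | zinc acetylide of 13 (triflate as second ligand) | COC(=O)OCC#C[Zn]OS(=O)(=O)C(F)(F)F | intermediate
15 | methyl (2E,5R,6R)-5,6-dichloro-9-hydroxy-12-[(methoxycarbonyl)oxy]-3,7,7-trimethyldodec-2-en-10-ynoate (C9 epimers) | COC(=O)OCC#CC(O)CC(C)(C)[C@@H](Cl)[C@H](Cl)C/C(C)=C/C(=O)OC | intermediate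
16 | methyl (2E,5R,6R)-5,6-dichloro-12-[(methoxycarbonyl)oxy]-3,7,7-trimethyl-9-oxododec-2-en-10-ynoate | COC(=O)OCC#CC(=O)CC(C)(C)[C@@H](Cl)[C@H](Cl)C/C(C)=C/C(=O)OC | intermediate
17 | methyl (2E,5R,6R,8Z)-5,6-dichloro-12-[(methoxycarbonyl)oxy]-3,7,7-trimethyl-9-[(triisopropylsilyl)oxy]dodeca-2,8-dien-10-ynoate | COC(=O)OCC#C/C(O[Si](C(C)C)(C(C)C)C(C)C)=C/C(C)(C)[C@@H](Cl)[C@H](Cl)C/C(C)=C/C(=O)OC | intermediate
18 | methyl (2E,5R,6R,8Z)-5,6-dichloro-3,7,7-trimethyl-9-[(triisopropylsilyl)oxy]dodeca-2,8,10,11-tetraenoate | C=C=C/C(O[Si](C(C)C)(C(C)C)C(C)C)=C/C(C)(C)[C@@H](Cl)[C@H](Cl)C/C(C)=C/C(=O)OC | intermediate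
19 | methyl 2α,3β-dichloro-6-(triisopropylsilyloxy)drima-6,8(12)-dien-11-oate | C=C1C=C(O[Si](C(C)C)(C(C)C)C(C)C)[C@H]2C(C)(C)[C@@H](Cl)[C@H](Cl)C[C@]2(C)[C@H]1C(=O)OC | intermediate
20 | 2α,3β-dichloro-6-(triisopropylsilyloxy)drima-6,8(12)-dien-11-al | C=C1C=C(O[Si](C(C)C)(C(C)C)C(C)C)[C@H]2C(C)(C)[C@@H](Cl)[C@H](Cl)C[C@]2(C)[C@H]1C=O | intermediate
21 | 2-(dichloromethyl)-4,4,5,5-tetramethyl-1,3,2-dioxaborolane | ClC(Cl)B1OC(C)(C)C(C)(C)O1 | starting material
22 | pinacol (11E)-2α,3β-dichloro-6-(triisopropylsilyloxy)-13,14,15,16-tetranorlabda-6,8(17),11-trien-12-ylboronate | C=C1C=C(O[Si](C(C)C)(C(C)C)C(C)C)[C@H]2C(C)(C)[C@@H](Cl)[C@H](Cl)C[C@]2(C)[C@H]1/C=C/B3OC(C)(C)C(C)(C)O3 | intermediate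
23 | 2α,3β-dichloro-6-(triisopropylsilyloxy)-13,14,15,16-tetranorlabda-6,8(17)-dien-12-al | C=C1C=C(O[Si](C(C)C)(C(C)C)C(C)C)[C@H]2C(C)(C)[C@@H](Cl)[C@H](Cl)C[C@]2(C)[C@H]1CC=O | intermediate
24 | (R)-4-benzyloxazolidin-2-one | O=C1N[C@H](Cc2ccccc2)CO1 | starting material
25 | methyl 4-chloro-4-oxobutanoate | COC(=O)CCC(=O)Cl | starting material
26 | methyl 4-[(4R)-4-benzyl-2-oxooxazolidin-3-yl]-4-oxobutanoate | COC(=O)CCC(=O)N1[C@H](Cc2ccccc2)COC1=O | intermediate
27 | dibutylboron (Z)-enolate of 26 | CCCCB(CCCC)O/C(=C\CC(=O)OC)N1[C@H](Cc2ccccc2)COC1=O | intermediate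
28 | dibutylboron aldolate of 29 | C=C1C=C(O[Si](C(C)C)(C(C)C)C(C)C)[C@H]2C(C)(C)[C@@H](Cl)[C@H](Cl)C[C@]2(C)[C@H]1C[C@H](OB(CCCC)CCCC)[C@@H](CC(=O)OC)C(=O)N3[C@H](Cc4ccccc4)COC3=O | intermediate
29 | syn-aldol adduct (12S,13R; C15 methyl ester; C16 acyl oxazolidinone) | C=C1C=C(O[Si](C(C)C)(C(C)C)C(C)C)[C@H]2C(C)(C)[C@@H](Cl)[C@H](Cl)C[C@]2(C)[C@H]1C[C@H](O)[C@@H](CC(=O)OC)C(=O)N3[C@H](Cc4ccccc4)COC3=O | intermediate
30 | hydroxy amide ester (12S,13R; C16 primary amide; C15 methyl ester) | C=C1C=C(O[Si](C(C)C)(C(C)C)C(C)C)[C@H]2C(C)(C)[C@@H](Cl)[C@H](Cl)C[C@]2(C)[C@H]1C[C@H](O)[C@@H](CC(=O)OC)C(N)=O | intermediate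
31 | 6-O-triisopropylsilyl dienol ether of haterumaimide B | C=C1C=C(O[Si](C(C)C)(C(C)C)C(C)C)[C@H]2C(C)(C)[C@@H](Cl)[C@H](Cl)C[C@]2(C)[C@H]1C[C@H](O)[C@H]1CC(=O)NC1=O | intermediate
32 | haterumaimide B | C=C1CC(=O)[C@H]2C(C)(C)[C@@H](Cl)[C@H](Cl)C[C@]2(C)[C@H]1C[C@H](O)[C@H]1CC(=O)NC1=O | target

## Step count and least certain steps

Total: 19 steps. The longest linear sequence is 17 steps (steps 1–3, 5–15 and 17–19). Steps 4 and 16 are side branches.

**Step 12 (key step).**
- *Risk:* The most likely failure is poor discrimination between the anti (trans-decalin) and syn (cis-decalin) transition states. Both place one carbon substituent of C10 under the diene, and the thermal endo preference of an ester is small. The second risk is a slow reaction, because C5–C10 joins a neopentyl carbon to a fully substituted one. That would let oligomerisation of the allene or loss of the silyl group compete.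
- *Fallback:* The dienophile is changed, not the conditions. Setting out from 18, reduction of the enoate with i-Bu2AlH (2.2 equiv, CH2Cl2, −78 °C) would give allylic alcohol F1. Oxidation with MnO2 would give enal F2. The formyl group lowers the LUMO further and has the stronger endo preference, so the cycloaddition should run at or below room temperature, if needed with Me2AlCl on the aldehyde. It comes back to the route directly at 20, which makes step 13 unnecessary.

**Step 11.**
- *Risk:* Hydride may be delivered to the propargylic terminus C17, giving the 2-alkyne in place of the allene. A palladium hydride may also isomerise or over-reduce the electron-rich vinylallene.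
- *Fallback:* This route is metal-free and sigmatropic. Setting out from 17, brief methanolysis of the carbonate (K2CO3, MeOH, 0 °C) would give propargylic alcohol F3. Mitsunobu displacement with 2-nitrobenzenesulfonylhydrazide (PPh3, diethyl azodicarboxylate, THF, −15 °C to rt) is followed by sigmatropic loss of dinitrogen, which places hydrogen on C7 by its mechanism. It comes back at 18.

**Step 14 (with the aldehyde from step 13).**
- *Risk:* C9–H of 20 is allylic and α to the formyl group. Enolisation would lead to epimerisation at C9 or to migration of C8=C17 into a push–pull conjugated system. The hindered carbonyl group may also make the olefination slow enough for this to matter.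
- *Fallback:* The aldehyde is avoided altogether, and C11–C12 is formed by a radical. Setting out from 19, full reduction (i-Bu2AlH, 2.5 equiv) would give primary alcohol F4. Treatment with I2, PPh3 and imidazole would give iodide F5. Radical carbonylation (Bu3SnH, AIBN, CO at about 80 atm, benzene, 80 °C) would add C12 as the formyl group, the iodide reacting far faster than the secondary chlorides. It comes back at 23.

**Step 18.**
- *Risk:* Ammonia may attack the endocyclic carbamate carbonyl of the hindered acyl oxazolidinone. The sequence may stall at a γ-lactone formed between O12 and C15. Retro-aldol cleavage or slow loss of the silyl group in methanolic ammonia may also occur.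
- *Fallback:* The auxiliary aldol is replaced by a catalytic ketene–aldehyde cyclocondensation. Setting out from 23 and 25, the alkaloid-catalysed reaction would give cis-β-lactone F6. The conditions are O-trimethylsilylquinine or its pseudoenantiomer (whichever gives 12S,13R), LiClO4 and i-Pr2NEt in CH2Cl2–Et2O at −78 °C. Ammonia in THF opens the strained acyl–O bond cleanly. The route comes back at 30, which closes to 31 with a catalytic amidine base in an aprotic solvent.

**Step 19.**
- *Risk:* γ-Protonation at C17, or base-catalysed re-enolisation of the product by fluoride or acetate, would move the alkene into conjugation with the ketone.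
- *Fallback:* The dienolate is generated reductively in a weakly acidic medium that contains no base. Setting out from 31, NBS (THF, −78 °C) would give γ-bromo enone F7. Zn in THF–aq NH4Cl at 0 °C would give the zinc dienolate, which is protonated at C7 as it forms. The diequatorial dichloride cannot reach the anti-periplanar geometry needed for reductive elimination. It comes back at 32.

## Further compounds

F1 | step 12 | (2E,5R,6R,8Z)-5,6-dichloro-3,7,7-trimethyl-9-[(triisopropylsilyl)oxy]dodeca-2,8,10,11-tetraen-1-ol | C=C=C/C(O[Si](C(C)C)(C(C)C)C(C)C)=C/C(C)(C)[C@@H](Cl)[C@H](Cl)C/C(C)=C/CO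
F2 | step 12 | (2E,5R,6R,8Z)-5,6-dichloro-3,7,7-trimethyl-9-[(triisopropylsilyl)oxy]dodeca-2,8,10,11-tetraenal | C=C=C/C(O[Si](C(C)C)(C(C)C)C(C)C)=C/C(C)(C)[C@@H](Cl)[C@H](Cl)C/C(C)=C/C=O
F3 | step 11 | methyl (2E,5R,6R,8Z)-5,6-dichloro-12-hydroxy-3,7,7-trimethyl-9-[(triisopropylsilyl)oxy]dodeca-2,8-dien-10-ynoate | OCC#C/C(O[Si](C(C)C)(C(C)C)C(C)C)=C/C(C)(C)[C@@H](Cl)[C@H](Cl)C/C(C)=C/C(=O)OC
F4 | step 14 | 2α,3β-dichloro-6-(triisopropylsilyloxy)drima-6,8(12)-dien-11-ol | C=C1C=C(O[Si](C(C)C)(C(C)C)C(C)C)[C@H]2C(C)(C)[C@@H](Cl)[C@H](Cl)C[C@]2(C)[C@H]1CO
F5 | step 14 | 2α,3β-dichloro-11-iodo-6-(triisopropylsilyloxy)drima-6,8(12)-diene | C=C1C=C(O[Si](C(C)C)(C(C)C)C(C)C)[C@H]2C(C)(C)[C@@H](Cl)[C@H](Cl)C[C@]2(C)[C@H]1CI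
F6 | step 18 | cis-β-lactone (12S,13R; O12–C16 lactone; CH2CO2CH3 on C13; ring B as in 23) | C=C1C=C(O[Si](C(C)C)(C(C)C)C(C)C)[C@H]2C(C)(C)[C@@H](Cl)[C@H](Cl)C[C@]2(C)[C@H]1C[C@@H]3OC(=O)[C@@H]3CC(=O)OC
F7 | step 19 | 17-bromo-Δ7-conjugated enone isomer of haterumaimide B | BrCC1=CC(=O)[C@H]2C(C)(C)[C@@H](Cl)[C@H](Cl)C[C@]2(C)[C@H]1C[C@H](O)[C@H]1CC(=O)NC1=O
A1 | alternative 1 | 2α,3β-dichloro-6-oxo-13,14,15,16-tetranorlabd-8(17)-en-12-al | C=C1CC(=O)[C@H]2C(C)(C)[C@@H](Cl)[C@H](Cl)C[C@]2(C)[C@H]1CC=O
A2 | alternative 1 | 2α,3β-dichloro-13,14,15,16-tetranorlabd-8(17)-en-12-al | C=C1CC[C@H]2C(C)(C)[C@@H](Cl)[C@H](Cl)C[C@]2(C)[C@H]1CC=O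
A3 | alternative 2 | tert-butyl{[1-((4R,5R)-4,5-dichloro-2,6,6-trimethylcyclohex-1-en-1-yl)ethenyl]oxy}dimethylsilane | C=C(O[Si](C)(C)C(C)(C)C)C1=C(C)C[C@@H](Cl)[C@H](Cl)C1(C)C
A4 | alternative 2 | methyl buta-2,3-dienoate | C=C=CC(=O)OC
A5 | alternative 2 | methyl 2α,3β-dichloro-6-(tert-butyldimethylsilyloxy)drima-5,8(12)-dien-11-oate | C=C1CC(O[Si](C)(C)C(C)(C)C)=C2C(C)(C)[C@@H](Cl)[C@H](Cl)C[C@]2(C)[C@H]1C(=O)OC
A6 | alternative 3 | monocyclic aldehyde (ring A with C5–CHO and C10 bearing C9H(isopropenyl)CH2CO2CH3) | O=C[C@H]1C(C)(C)[C@@H](Cl)[C@H](Cl)C[C@]1(C)[C@@H](CC(=O)OC)C(C)=C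
A7 | alternative 3 | methyl 2α,3β-dichloro-6-hydroxy-13,14,15,16-tetranorlabd-8(17)-en-12-oate | C=C1CC(O)[C@H]2C(C)(C)[C@@H](Cl)[C@H](Cl)C[C@]2(C)[C@H]1CC(=O)OC
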